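## Analysis of the target

The target (33) is a trans-fused decalin of the eremophilane type. Ring A (C1–C5, C10) carries the C3 senecioate, the secondary methyl C15 on C4 and the angular methyl C14 on the quaternary C5. Ring B (C5–C10) carries the isopropenyl group on C7, the C8 ketone and the C9 tiglate. The six stereocentres are 3R,4R,5R,7S,9S,10R. C14 and H-10 are anti (trans fusion), C14 and C15 are cis, the C3 oxygen is trans to C15, and the C7 and C9 substituents lie on the face opposite C14, so every substituent except the angular methyl is equatorial on the chair–chair decalin. C7 and C9 flank the ketone and are therefore epimerisable but thermodynamically correct, whereas C3, C4, C5 and C10 must be set under kinetic control. The sensitive groups are the β,γ-unsaturated ketone (H-7 is α to C8 and allylic, so acid or base can move C11=C12 into conjugation and delete C7), the α-acyloxy ketone at C9, and two different α,β-unsaturated esters that have to be introduced one after the other. The hard part is the contiguous C3–C4–C5–C10 array, in which a quaternary carbon sits between a methyl-bearing carbon and the ring fusion with no carbonyl in ring A to build it from. The strategy rests on the ring-fusion bond C5–C10, which joins the quaternary carbon to the carbon β to the C8 ketone: cutting it opens both rings to one ten-membered ring with a C9=C10 enone and an exocyclic methylene (C14) on C5.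

## Retrosynthetic reasoning

**33 ⇒ 31 (C11=C12).** The isopropenyl double bond is formed last, by elimination from the tertiary carbinol 31. The β,γ-unsaturated ketone is the most fragile function of 33, and a carbinol at C11 lets every basic or nucleophilic step be run before it exists. The forward elimination has to take a methyl hydrogen and not H-7.

**31 ⇒ 29 + 30, and 28 ⇒ 26 + 27 (two acyl–oxygen bonds).** The two esters are cut one at a time. The C9 hydroxyl of 26 is acylated with 27 while C3 and C11 are silylated. Removal of both silyl groups gives diol 29, in which only the secondary C3 hydroxyl can react with 30. No selective acylation between two secondary alcohols is needed.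

**26 ⇒ 24 (C9–O).** The C9 oxygen is introduced by hydroxylation of the C8 enolate formed toward C9. In 24 the other α-carbon, C7, is tertiary and carries the bulky silyloxy-isopropyl group, so kinetic deprotonation should go to C9. The axial C14 methyl blocks the β face, and this should give the equatorial 9α-alcohol.

**23 ⇒ 19 + 20 (C7–C11).** The three-carbon unit is cut off as acetone (20), and the forward reaction is an aldol at C7. A trans-fused decalone of this kind enolises away from the ring fusion, so decalone 19 needs no blocking group. Silylation to 24 then prevents retro-aldol cleavage.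

**19 ⇒ 16 (C5–C10, key disconnection).** Homolytic cleavage of the ring fusion bond, with removal of one hydrogen from C14 and one from C9, leads to cyclodecenone 16. One bond then makes both six-membered rings, the quaternary carbon and the ring fusion. The precursor holds only the C3 and C4 stereocentres. The forward reaction must create a tertiary C5 radical selectively and let it add across the ring to C10.

**16 ⇒ 15 ⇒ 14 (C8–C9).** The ten-membered ring is opened at the bond between the carbonyl carbon and the alkene, which leads to iodoalkenyl aldehyde 14 and a chromium-mediated ring closure. Olefin metathesis at C9=C10 was not used: a terminal alkene at C10 and the C5 methylene would be 1,7-related and would close a cyclohexene much faster than the ten-membered ring. The iodoalkene fixes the (E) geometry before the ring exists.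

**14 ⇒ 13 ⇒ 12 ⇒ 9 + 11 (C5=C14 and C5–C6).** The methylene is traced back to the C5 ketone of 12, and the C6–C8 chain to the acetal-bearing Grignard reagent 11, which adds to Weinreb amide 9. Carbon C5 is thus the carboxyl carbon of an aldol product.

**9 ⇒ 8 ⇒ 7 ⇒ 5 + 4 (C3–C4).** The syn relationship of the C3 oxygen and the C4 methyl is that of an auxiliary-controlled syn aldol between propionimide 5 and aldehyde 4. Both stereocentres of the key-step precursor come from this one step. An addition to an α-methyl aldehyde would control C3 less reliably.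

**4 ⇒ 3 ⇒ 1, and 11 ⇒ 10.** Aldehyde 4 comes from pent-4-yn-1-ol (1) by hydrometalation–iodination and oxidation. Grignard reagent 11 comes from bromide 10.

## Alternatives that were turned down

**Alternative 1:** Ring B by a [4+2] cycloaddition.
- Disconnection: C5–C6 and C7–C8, which leads to the ring-A enol-ether diene A1 (C8=C9–C10=C5) and methyl vinyl ketone A2.
- Forward key step: cycloaddition under high pressure or mild Lewis acid to cycloadduct A3, with the alkoxy carbon C8 bonding to the acetyl-bearing carbon (ortho orientation).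
- For it: the C7 acetyl group of A3 is a regiochemically unambiguous precursor of the isopropenyl group. C8 arrives oxygenated. A syn addition across the remaining C9=C10 bond from the face opposite C14 could deliver H-10 and the C9 oxygen together. On these three points it is stronger than the chosen route, whose endgame is longer and ends with a regiochemically delicate elimination.
- Against it: the quaternary carbon must form at a fully substituted diene terminus next to C4, where cycloadditions are slow and only the C4 methyl selects the face. The enol ether limits the Lewis acid strength. A1 itself needs a separate synthesis carrying C3 and C4.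
- Comparison: the chosen strategy forms C5 by an intramolecular radical addition that is less sensitive to crowding, and obtains C3 and C4 from one aldol. In place of the better-functionalised ring B of A3 it offers a precursor whose risk is confined to one step.

**Alternative 2:** Enzymatic cyclisation.
- Disconnection: C6–C7 and C5–C10, together with a hydride shift and a methyl shift, back to farnesyl diphosphate A4.
- Forward key step: a class one terpene cyclase (aristolochene synthase) ionises A4 and delivers (+)-aristolochene A5.
- For it: one step builds both rings, the isopropenyl group and C4, C5 and C7 in the configuration of the target. No chemical route matches this, and on skeleton construction it is clearly stronger than the chosen strategy.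
- Against it: A5 contains no oxygen. C3 is an unactivated methylene with no neighbouring handle. C8 and C9 would have to be oxidised next to C9=C10 in competition with the isopropenyl alkene and the other allylic positions, and H-10 still has to be added trans. The enzyme and the diphosphate must also be produced.
- Comparison: the chosen strategy carries the C3 oxygen from its third step and uses ordinary reagents. It offers oxygenation at defined positions in place of skeletal economy.

**Alternative 3:** Ring A by a quinone Diels–Alder reaction.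
- Disconnection: C4–C5 and C1–C10, which leads to methoxy-methyl-benzoquinone A6 and silyloxydiene A7.
- Forward key step: an endo cycloaddition at the methyl-bearing quinone alkene under a chiral, chelating Lewis acid of tetravalent titanium, giving cycloadduct A8.
- For it: it is convergent and catalytic in chirality. Ring B arrives with oxygen at C8 and C9, and C3 is already an enol ether. In step count to a bicyclic core and in having the C9 oxygen in place it is stronger than the chosen route.
- Against it: A8 is cis-fused. Because the methyl of A7 sits on the outside of the diene, the endo transition state places the C4 methyl trans to the C5 methyl. Both C10 and C4 would therefore have to be epimerised through adjacent ketones, against uncertain thermodynamics. The C6 oxygen is surplus and must be removed, the C3 ketone must be reduced selectively, and C7 must be alkylated on a vinylogous ester.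
- Comparison: the chosen strategy aims directly at the trans fusion and the cis methyls and introduces no oxygen that has to be taken out again. It gives up the pre-oxidised ring B for this.

Key step: step 12

Remark: positions are cited in eremophilane numbering (C1–C15) also for open-chain and ten-membered intermediates. β is the face of the angular methyl C14. Compound 15 is carried as a mixture of carbinol epimers because that carbon becomes the C8 carbonyl.

## Route

Step 1
Reactants: 1 pent-4-yn-1-ol
Product: 3 (E)-5-iodopent-4-en-1-ol, via the (E)-alkenylzirconocene chloride 2 (not isolated)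
Conditions: Cp2Zr(H)Cl (2.2 equiv), THF, 0 °C → rt; I2, THF, −20 °C; aq. Na2S2O3
Reagents that add atoms: iodine, II
Why: Hydrozirconation–iodination: syn addition of Zr–H places the metal on the terminal carbon and iodinolysis with retention gives the (E)-iodoalkene; the first equivalent of hydride is consumed by the hydroxyl group.

Step 2
Reactants: 3 (E)-5-iodopent-4-en-1-ol
Product: 4 (E)-5-iodopent-4-enal
Conditions: PhI(OAc)2 (1.1 equiv), TEMPO (0.1 equiv), CH2Cl2, rt
Reagents that add atoms: none
Why: TEMPO-catalysed oxidation of a primary alcohol stops at the aldehyde and leaves the iodoalkene untouched.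

Step 3
Reactants: 5 (S)-4-benzyl-3-propionyloxazolidin-2-one; 4 (E)-5-iodopent-4-enal
Product: 7 (S)-4-benzyl-3-[(2S,3R,6E)-3-hydroxy-7-iodo-2-methylhept-6-enoyl]oxazolidin-2-one, via the (Z)-dibutylboron enolate 6 (not isolated)
Conditions: Bu2BOTf, i-Pr2NEt, CH2Cl2, 0 °C; then 4, −78 → 0 °C; pH 7 buffer, MeOH, H2O2, 0 °C
Reagents that add atoms: none
Why: Evans syn aldol: the (Z)-boron enolate reacts through a closed chair transition state on the face away from the benzyl group, which sets the future C3 (carbinol) and C4 (methyl) centres with the syn relationship and the absolute configuration of the target.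

Step 4
Reactants: 7 (S)-4-benzyl-3-[(2S,3R,6E)-3-hydroxy-7-iodo-2-methylhept-6-enoyl]oxazolidin-2-one
Product: 8 (2S,3R,6E)-3-hydroxy-7-iodo-N-methoxy-N,2-dimethylhept-6-enamide
Conditions: MeNH(OMe)·HCl, AlMe3, CH2Cl2, −20 → 0 °C; aq. potassium sodium tartrate (KNaC4H4O6)
Reagents that add atoms: N,O-dimethylhydroxylamine hydrochloride, CNOC.Cl
Why: Aluminium-amide transamination of the imide (Weinreb amide formation) is assisted by the free β-hydroxyl, does not epimerise the α-carbon, and releases the auxiliary for recovery.

Step 5
Reactants: 8 (2S,3R,6E)-3-hydroxy-7-iodo-N-methoxy-N,2-dimethylhept-6-enamide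
Product: 9 (2S,3R,6E)-3-[(tert-butyldimethylsilyl)oxy]-7-iodo-N-methoxy-N,2-dimethylhept-6-enamide
Conditions: TBSOTf, 2,6-lutidine, CH2Cl2, −78 → 0 °C
Reagents that add atoms: tert-butyldimethylsilyl trifluoromethanesulfonate, CC(C)(C)[Si](C)(C)OS(=O)(=O)C(F)(F)F
Why: Silylation with the silyl triflate and a hindered base protects the C3 hydroxyl without retro-aldol cleavage or epimerisation.

Step 6
Reactants: 10 2-(2-bromoethyl)-1,3-dioxolane
Product: 11 [2-(1,3-dioxolan-2-yl)ethyl]magnesium bromide (THF solution, used directly)
Conditions: Mg turnings, 1,2-dibromoethane (cat.), THF, 20–30 °C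
Reagents that add atoms: magnesium, [Mg]
Why: Grignard formation from a primary bromide; the temperature is kept low because this acetal-bearing reagent decomposes on heating.

Step 7
Reactants: 9 (2S,3R,6E)-3-[(tert-butyldimethylsilyl)oxy]-7-iodo-N-methoxy-N,2-dimethylhept-6-enamide; 11 [2-(1,3-dioxolan-2-yl)ethyl]magnesium bromide
Product: 12 (4S,5R,8E)-5-[(tert-butyldimethylsilyl)oxy]-1-(1,3-dioxolan-2-yl)-9-iodo-4-methylnon-8-en-3-one
Conditions: 11 (2.5 equiv), THF, 0 °C → rt; aq. NH4Cl
Reagents that add atoms: none
Why: Grignard addition to a Weinreb amide stops at the stable chelated adduct, so the ketone (C5) is released only on work-up and neither over-addition nor α-epimerisation is expected; an alkenyl iodide does not exchange with an alkyl Grignard reagent at this temperature.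

Step 8
Reactants: 12 (4S,5R,8E)-5-[(tert-butyldimethylsilyl)oxy]-1-(1,3-dioxolan-2-yl)-9-iodo-4-methylnon-8-en-3-one
Product: 13 2-[(4R,5R,8E)-5-[(tert-butyldimethylsilyl)oxy]-9-iodo-4-methyl-3-methylidenenon-8-en-1-yl]-1,3-dioxolane
Conditions: Cp2TiMe2 (3 equiv), toluene, 70 °C, dark
Reagents that add atoms: dimethyltitanocene, C[Ti](C)(C1C=CC=C1)C1C=CC=C1
Why: Petasis methylenation is neutral and non-basic, so the C4 centre α to the ketone is not epimerised and the β-silyloxy group is not eliminated; the acetal and the internal iodoalkene are inert to the reagent.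

Step 9
Reactants: 13 2-[(4R,5R,8E)-5-[(tert-butyldimethylsilyl)oxy]-9-iodo-4-methyl-3-methylidenenon-8-en-1-yl]-1,3-dioxolane
Product: 14 (5R,6R,9E)-6-[(tert-butyldimethylsilyl)oxy]-10-iodo-5-methyl-4-methylidenedec-9-enal
Conditions: PPTS (0.3 equiv), acetone/H2O (9:1), 55 °C
Reagents that add atoms: water, O
Why: Mild acid-catalysed acetal hydrolysis; a secondary tert-butyldimethylsilyl ether next to a branched carbon and the 1,1-disubstituted alkene should survive this weak acid.

Step 10
Reactants: 14 (5R,6R,9E)-6-[(tert-butyldimethylsilyl)oxy]-10-iodo-5-methyl-4-methylidenedec-9-enal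
Product: 15 (2E,6R,7R)-6-[(tert-butyldimethylsilyl)oxy]-7-methyl-8-methylidenecyclodec-2-en-1-ol (both C1 epimers)
Conditions: CrCl2 (8 equiv), NiCl2 (0.02 equiv), DMSO/THF, rt, slow addition of 14 (final 0.003 M)
Reagents that add atoms: none
Why: Intramolecular Nozaki–Hiyama–Kishi reaction: nickel catalysis activates the carbon–iodine bond and divalent chromium mediates chemoselective addition to the aldehyde with retention of the (E) geometry; high dilution favours ring closure, and the 1,1-disubstituted alkene does not take part.

Step 11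
Reactants: 15 (2E,6R,7R)-6-[(tert-butyldimethylsilyl)oxy]-7-methyl-8-methylidenecyclodec-2-en-1-ol
Product: 16 (2E,6R,7R)-6-[(tert-butyldimethylsilyl)oxy]-7-methyl-8-methylidenecyclodec-2-en-1-one
Conditions: Dess–Martin periodinane, NaHCO3, CH2Cl2, 0 °C → rt
Reagents that add atoms: none
Why: Buffered Dess–Martin oxidation converts both allylic alcohol epimers into the (E)-enone under neutral conditions that should not move either double bond.

Step 12
Reactants: 16 (2E,6R,7R)-6-[(tert-butyldimethylsilyl)oxy]-7-methyl-8-methylidenecyclodec-2-en-1-one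
Product: 19 (4aS,5R,6R,8aS)-6-[(tert-butyldimethylsilyl)oxy]-4a,5-dimethyloctahydronaphthalen-2(1H)-one, via the tertiary C5 radical 17 (not isolated), via the C9 α-keto radical 18 (not isolated)
Conditions: Fe(acac)3 (0.3 equiv), PhSiH3 (2.5 equiv), EtOH/ethylene glycol (5:1), 0.01 M, 60 °C
Reagents that add atoms: none
Why: Proposed new method: an iron hydride formed from Fe(acac)3 and PhSiH3 transfers a hydrogen atom to the terminal carbon of the electron-rich methylene of 16, which creates the C14 methyl and the tertiary radical 17; this nucleophilic radical adds across the ring to C10, the β-carbon of the (E)-enone, and the α-keto radical 18 is reduced by divalent iron to the enolate and protonated at C9 by ethanol, which returns trivalent iron. The closest known reaction type is the Fe(acac)3/PhSiH3 hydrogen-atom-transfer olefin–enone (Giese-type) cyclisation, and transannular radical additions to macrocyclic enones are known for radicals made in other ways, but the hydride-initiated transannular closure of a ten-membered ring is untested. The single C5–C10 bond closes ring A in a 6-exo-trig sense (C9 stays outside the ring) and ring B in a 6-endo-trig sense (C9 inside). C10 is controlled by the (E) geometry of the enone, which puts H-10 and C9 on opposite faces, so that a chair–chair transition state leaves H-10 and the new C14 methyl trans-diaxial (trans fusion). C5 is controlled by the C3 and C4 centres: only one of the two chair–chair arrangements keeps the silyloxy group and the C4 methyl equatorial, and it places C14 cis to C15. The step needs hydrogen-atom transfer to the methylene and not to the enone, which the preference of such metal hydrides for electron-rich 1,1-disubstituted alkenes should secure. It needs ring closure faster than quenching of 17, which the proximity of C5 and C10 in the ring and high dilution favour. It needs attack at C10 and not C9, which the polarity match between a nucleophilic radical and the enone β-carbon provides.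

Step 13
Reactants: 19 (4aS,5R,6R,8aS)-6-[(tert-butyldimethylsilyl)oxy]-4a,5-dimethyloctahydronaphthalen-2(1H)-one; 20 acetone
Product: 23 (3S,4aS,5R,6R,8aS)-6-[(tert-butyldimethylsilyl)oxy]-3-(2-hydroxypropan-2-yl)-4a,5-dimethyloctahydronaphthalen-2(1H)-one, via the lithium enolate 21 (not isolated), via the chlorozinc enolate 22 (not isolated)
Conditions: LiN(i-Pr)2 (1.1 equiv), THF, −78 °C; ZnCl2, −78 °C; acetone, −78 → −40 °C; aq. NH4Cl
Reagents that add atoms: none
Why: Kinetic enolisation of a trans-fused decalone of this type goes away from the ring fusion (toward C7, as 3-keto-5α-steroids enolise toward C2), and the zinc enolate adds to acetone in a directed aldol whose zinc aldolate resists retro-aldol cleavage. The electrophile approaches C7 from the α face, away from the 1,3-diaxial C14 methyl, which gives the equatorial (7S) side chain; this is also the thermodynamic epimer.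

Step 14
Reactants: 23 (3S,4aS,5R,6R,8aS)-6-[(tert-butyldimethylsilyl)oxy]-3-(2-hydroxypropan-2-yl)-4a,5-dimethyloctahydronaphthalen-2(1H)-one
Product: 24 (3S,4aS,5R,6R,8aS)-6-[(tert-butyldimethylsilyl)oxy]-4a,5-dimethyl-3-{2-[(triethylsilyl)oxy]propan-2-yl}octahydronaphthalen-2(1H)-one
Conditions: TESOTf, 2,6-lutidine, CH2Cl2, −78 → 0 °C
Reagents that add atoms: triethylsilyl trifluoromethanesulfonate, CC[Si](CC)(CC)OS(=O)(=O)C(F)(F)F
Why: Silylation of the tertiary alcohol with a silyl triflate blocks retro-aldol cleavage in the next step and adds bulk around H-7.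

Step 15
Reactants: 24 (3S,4aS,5R,6R,8aS)-6-[(tert-butyldimethylsilyl)oxy]-4a,5-dimethyl-3-{2-[(triethylsilyl)oxy]propan-2-yl}octahydronaphthalen-2(1H)-one
Product: 26 (1S,3S,4aR,5R,6R,8aR)-6-[(tert-butyldimethylsilyl)oxy]-1-hydroxy-4a,5-dimethyl-3-{2-[(triethylsilyl)oxy]propan-2-yl}octahydronaphthalen-2(1H)-one, via the potassium enolate 25 (not isolated)
Conditions: KN(SiMe3)2 (1.2 equiv), THF, −78 °C; 2-(phenylsulfonyl)-3-phenyloxaziridine, −78 °C; aq. NH4Cl
Reagents that add atoms: 2-(phenylsulfonyl)-3-phenyloxaziridine, O=S(=O)(c1ccccc1)N1OC1c1ccccc1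
Why: Kinetic deprotonation by the bulky amide should occur at the C9 methylene and not at the tertiary, shielded C7, and the enolate is hydroxylated by the N-sulfonyloxaziridine (Davis oxidation). Oxygen is delivered to the α face of C9, opposite the axial C14 methyl, which gives the equatorial 9α-alcohol (9S); this is also the more stable epimer.

Step 16
Reactants: 26 (1S,3S,4aR,5R,6R,8aR)-6-[(tert-butyldimethylsilyl)oxy]-1-hydroxy-4a,5-dimethyl-3-{2-[(triethylsilyl)oxy]propan-2-yl}octahydronaphthalen-2(1H)-one; 27 (E)-2-methylbut-2-enoyl chloride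
Product: 28 (1S,3S,4aR,5R,6R,8aR)-6-[(tert-butyldimethylsilyl)oxy]-4a,5-dimethyl-2-oxo-3-{2-[(triethylsilyl)oxy]propan-2-yl}decahydronaphthalen-1-yl (E)-2-methylbut-2-enoate
Conditions: 27 (2 equiv), pyridine, DMAP (0.2 equiv), CH2Cl2, 0 °C → rt
Reagents that add atoms: none
Why: DMAP-catalysed acylation of the only free hydroxyl; the weak base pyridine avoids ketene formation from the acid chloride and epimerisation at C9.

Step 17
Reactants: 28 (1S,3S,4aR,5R,6R,8aR)-6-[(tert-butyldimethylsilyl)oxy]-4a,5-dimethyl-2-oxo-3-{2-[(triethylsilyl)oxy]propan-2-yl}decahydronaphthalen-1-yl (E)-2-methylbut-2-enoate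
Product: 29 (1S,3S,4aR,5R,6R,8aR)-6-hydroxy-3-(2-hydroxypropan-2-yl)-4a,5-dimethyl-2-oxodecahydronaphthalen-1-yl (E)-2-methylbut-2-enoate
Conditions: HF·pyridine, pyridine, THF, 0 °C → rt
Reagents that add atoms: none
Why: Buffered hydrogen fluoride cleaves both silyl ethers; the ester, the α-acyloxy ketone and the tertiary β-hydroxy ketone should tolerate these weakly acidic conditions.

Step 18
Reactants: 29 (1S,3S,4aR,5R,6R,8aR)-6-hydroxy-3-(2-hydroxypropan-2-yl)-4a,5-dimethyl-2-oxodecahydronaphthalen-1-yl (E)-2-methylbut-2-enoate; 30 3-methylbut-2-enoyl chloride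
Product: 31 (1S,3S,4aR,5R,6R,8aR)-3-(2-hydroxypropan-2-yl)-4a,5-dimethyl-6-[(3-methylbut-2-enoyl)oxy]-2-oxodecahydronaphthalen-1-yl (E)-2-methylbut-2-enoate
Conditions: 30 (1.5 equiv), pyridine, DMAP (0.1 equiv), CH2Cl2, 0 °C
Reagents that add atoms: none
Why: DMAP-catalysed acylation is selective for the secondary, equatorial C3 hydroxyl because the tertiary carbinol does not react under these conditions; pyridine in place of a trialkylamine limits deconjugation of the senecioyl unit.

Step 19
Reactants: 31 (1S,3S,4aR,5R,6R,8aR)-3-(2-hydroxypropan-2-yl)-4a,5-dimethyl-6-[(3-methylbut-2-enoyl)oxy]-2-oxodecahydronaphthalen-1-yl (E)-2-methylbut-2-enoate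
Product: 33 (1S,3S,4aR,5R,6R,8aR)-4a,5-dimethyl-6-[(3-methylbut-2-enoyl)oxy]-2-oxo-3-(prop-1-en-2-yl)decahydronaphthalen-1-yl (E)-2-methylbut-2-enoate (the target), via the chlorosulfite 32 (not isolated)
Conditions: SOCl2 (1.5 equiv), pyridine, CH2Cl2, −30 → 0 °C
Reagents that add atoms: none
Why: Dehydration of a tertiary alcohol through its chlorosulfite with pyridine as base is an E2-type elimination under kinetic control. It should take one of the six unhindered methyl hydrogens and not the single hindered H-7, whose anti-periplanar rotamer is the most crowded, so that the isopropenyl group forms without touching C7. The weak base and low temperature leave the esters and the C7 and C9 centres alone.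

## Compound list

1 | pent-4-yn-1-ol | C#CCCCO | starting material
2 | (E)-alkenylzirconocene chloride from 1 (oxygen also zirconated; cyclopentadienyl ligands drawn σ-bonded; formed in the flask) | Cl[Zr](C1C=CC=C1)(C1C=CC=C1)/C=C/CCCO[Zr](Cl)(C1C=CC=C1)C1C=CC=C1 | intermediate
3 | (E)-5-iodopent-4-en-1-ol | OCCC/C=C/I | intermediate
4 | (E)-5-iodopent-4-enal | O=CCC/C=C/I | intermediate
5 | (S)-4-benzyl-3-propionyloxazolidin-2-one | CCC(=O)N1[C@@H](Cc2ccccc2)COC1=O | starting material
6 | (Z)-dibutylboron enolate of 5 (formed in the flask) | C/C=C(\OB(CCCC)CCCC)N1[C@@H](Cc2ccccc2)COC1=O | intermediate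
7 | (S)-4-benzyl-3-[(2S,3R,6E)-3-hydroxy-7-iodo-2-methylhept-6-enoyl]oxazolidin-2-one | I/C=C/CC[C@@H](O)[C@H](C)C(=O)N1[C@@H](Cc2ccccc2)COC1=O | intermediate
8 | (2S,3R,6E)-3-hydroxy-7-iodo-N-methoxy-N,2-dimethylhept-6-enamide | I/C=C/CC[C@@H](O)[C@H](C)C(=O)N(C)OC | intermediate
9 | (2S,3R,6E)-3-[(tert-butyldimethylsilyl)oxy]-7-iodo-N-methoxy-N,2-dimethylhept-6-enamide | I/C=C/CC[C@@H](O[Si](C)(C)C(C)(C)C)[C@H](C)C(=O)N(C)OC | intermediate
10 | 2-(2-bromoethyl)-1,3-dioxolane | BrCCC1OCCO1 | starting material
11 | [2-(1,3-dioxolan-2-yl)ethyl]magnesium bromide | Br[Mg]CCC1OCCO1 | intermediate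
12 | (4S,5R,8E)-5-[(tert-butyldimethylsilyl)oxy]-1-(1,3-dioxolan-2-yl)-9-iodo-4-methylnon-8-en-3-one | I/C=C/CC[C@@H](O[Si](C)(C)C(C)(C)C)[C@H](C)C(=O)CCC1OCCO1 | intermediate
13 | 2-[(4R,5R,8E)-5-[(tert-butyldimethylsilyl)oxy]-9-iodo-4-methyl-3-methylidenenon-8-en-1-yl]-1,3-dioxolane | I/C=C/CC[C@@H](O[Si](C)(C)C(C)(C)C)[C@H](C)C(=C)CCC1OCCO1 | intermediate
14 | (5R,6R,9E)-6-[(tert-butyldimethylsilyl)oxy]-10-iodo-5-methyl-4-methylidenedec-9-enal | I/C=C/CC[C@@H](O[Si](C)(C)C(C)(C)C)[C@H](C)C(=C)CCC=O | intermediate
15 | (2E,6R,7R)-6-[(tert-butyldimethylsilyl)oxy]-7-methyl-8-methylidenecyclodec-2-en-1-ol (both C1 epimers) | OC1/C=C/CC[C@@H](O[Si](C)(C)C(C)(C)C)[C@H](C)C(=C)CC1 | intermediate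
16 | (2E,6R,7R)-6-[(tert-butyldimethylsilyl)oxy]-7-methyl-8-methylidenecyclodec-2-en-1-one | O=C1/C=C/CC[C@@H](O[Si](C)(C)C(C)(C)C)[C@H](C)C(=C)CC1 | intermediate
17 | tertiary C5 radical of the cyclodecenone (ring position 8, now bearing the C14 methyl; formed in the flask) | O=C1/C=C/CC[C@@H](O[Si](C)(C)C(C)(C)C)[C@H](C)[C](C)CC1 | intermediate
18 | C9 α-keto radical of the trans-fused decalone (formed in the flask) | C1C[C@]2(C)[C@@H](C)[C@H](O[Si](C)(C)C(C)(C)C)CC[C@H]2[CH]C1=O | intermediate
19 | (4aS,5R,6R,8aS)-6-[(tert-butyldimethylsilyl)oxy]-4a,5-dimethyloctahydronaphthalen-2(1H)-one (C8 ketone, 3α-silyloxy, 4β,5β-dimethyl, 10α-H) | C1C[C@]2(C)[C@@H](C)[C@H](O[Si](C)(C)C(C)(C)C)CC[C@H]2CC1=O | intermediate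
20 | acetone | CC(C)=O | starting material
21 | lithium C7=C8 enolate of 19 (formed in the flask) | [Li]OC1=CC[C@]2(C)[C@@H](C)[C@H](O[Si](C)(C)C(C)(C)C)CC[C@H]2C1 | intermediate
22 | chlorozinc C7=C8 enolate of 19 (formed in the flask) | Cl[Zn]OC1=CC[C@]2(C)[C@@H](C)[C@H](O[Si](C)(C)C(C)(C)C)CC[C@H]2C1 | intermediate
23 | (3S,4aS,5R,6R,8aS)-6-[(tert-butyldimethylsilyl)oxy]-3-(2-hydroxypropan-2-yl)-4a,5-dimethyloctahydronaphthalen-2(1H)-one | CC(C)(O)[C@@H]1C[C@]2(C)[C@@H](C)[C@H](O[Si](C)(C)C(C)(C)C)CC[C@H]2CC1=O | intermediate
24 | (3S,4aS,5R,6R,8aS)-6-[(tert-butyldimethylsilyl)oxy]-4a,5-dimethyl-3-{2-[(triethylsilyl)oxy]propan-2-yl}octahydronaphthalen-2(1H)-one | CC[Si](CC)(CC)OC(C)(C)[C@@H]1C[C@]2(C)[C@@H](C)[C@H](O[Si](C)(C)C(C)(C)C)CC[C@H]2CC1=O | intermediate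
25 | potassium C8=C9 enolate of 24 (formed in the flask) | CC[Si](CC)(CC)OC(C)(C)[C@@H]1C[C@]2(C)[C@@H](C)[C@H](O[Si](C)(C)C(C)(C)C)CC[C@H]2C=C1O[K] | intermediate
26 | (1S,3S,4aR,5R,6R,8aR)-6-[(tert-butyldimethylsilyl)oxy]-1-hydroxy-4a,5-dimethyl-3-{2-[(triethylsilyl)oxy]propan-2-yl}octahydronaphthalen-2(1H)-one | CC[Si](CC)(CC)OC(C)(C)[C@@H]1C[C@]2(C)[C@@H](C)[C@H](O[Si](C)(C)C(C)(C)C)CC[C@H]2[C@H](O)C1=O | intermediate
27 | (E)-2-methylbut-2-enoyl chloride (tigloyl chloride) | ClC(=O)/C(C)=C/C | starting material
28 | (1S,3S,4aR,5R,6R,8aR)-6-[(tert-butyldimethylsilyl)oxy]-4a,5-dimethyl-2-oxo-3-{2-[(triethylsilyl)oxy]propan-2-yl}decahydronaphthalen-1-yl (E)-2-methylbut-2-enoate | CC[Si](CC)(CC)OC(C)(C)[C@@H]1C[C@]2(C)[C@@H](C)[C@H](O[Si](C)(C)C(C)(C)C)CC[C@H]2[C@H](OC(=O)/C(C)=C/C)C1=O | intermediate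
29 | (1S,3S,4aR,5R,6R,8aR)-6-hydroxy-3-(2-hydroxypropan-2-yl)-4a,5-dimethyl-2-oxodecahydronaphthalen-1-yl (E)-2-methylbut-2-enoate | CC(C)(O)[C@@H]1C[C@]2(C)[C@@H](C)[C@H](O)CC[C@H]2[C@H](OC(=O)/C(C)=C/C)C1=O | intermediate
30 | 3-methylbut-2-enoyl chloride (senecioyl chloride) | CC(C)=CC(Cl)=O | starting material
31 | (1S,3S,4aR,5R,6R,8aR)-3-(2-hydroxypropan-2-yl)-4a,5-dimethyl-6-[(3-methylbut-2-enoyl)oxy]-2-oxodecahydronaphthalen-1-yl (E)-2-methylbut-2-enoate | CC(C)(O)[C@@H]1C[C@]2(C)[C@@H](C)[C@H](OC(=O)C=C(C)C)CC[C@H]2[C@H](OC(=O)/C(C)=C/C)C1=O | intermediate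
32 | chlorosulfite of 31 at the tertiary oxygen (formed in the flask) | CC(C)(OS(Cl)=O)[C@@H]1C[C@]2(C)[C@@H](C)[C@H](OC(=O)C=C(C)C)CC[C@H]2[C@H](OC(=O)/C(C)=C/C)C1=O | intermediate
33 | (1S,3S,4aR,5R,6R,8aR)-4a,5-dimethyl-6-[(3-methylbut-2-enoyl)oxy]-2-oxo-3-(prop-1-en-2-yl)decahydronaphthalen-1-yl (E)-2-methylbut-2-enoate | C=C(C)[C@@H]1C[C@]2(C)[C@@H](C)[C@H](OC(=O)C=C(C)C)CC[C@H]2[C@H](OC(=O)/C(C)=C/C)C1=O | target

## Step count and least certain steps

Total: 19 steps. Longest linear sequence: 18 steps (steps 1–5 and 7–19, from pent-4-yn-1-ol); step 6 is the only side branch.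

**Step 12 (key step, new method).**
- What may go wrong: radical 17 may be quenched before it reaches C10. Hydrogen-atom transfer is reversible, so the double bond can move into the ring, which would erase C4. A second hydrogen can saturate the alkene, or the hydride can attack the strained enone first. All of these compete because the closure needs one particular ring conformation. Closure through a chair–boat arrangement, giving the cis-fused or C5-epimeric decalone, cannot be excluded either, since facial control rests on a conformational argument.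
- Fallback (sets out from 15, returns at 19): the same radical is made without any metal hydride present during the ring closure.
 - Mukaiyama hydration of the methylene of 15 (Co(acac)2, PhSiH3, O2, THF/i-PrOH; oxygen traps the tertiary radical faster than it can cyclise onto an unactivated alkene) gives the diol F1.
 - Dess–Martin oxidation of the allylic alcohol gives the hydroxy enone F2.
 - Methyl chlorooxoacetate, Et3N and DMAP give the tertiary methyl oxalate F3, and one equivalent of CsOH in THF/H2O gives the caesium oxalate F4.
 - Visible-light photoredox decarboxylation (Ir[dF(CF3)ppy]2(dtbbpy)PF6, blue light, DME/DMF/H2O, 60 °C) releases radical 17, which closes to 18; reduction by the photocatalyst and protonation then give 19.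
 - Tertiary alkyl oxalates are established sources of tertiary radicals for conjugate addition to enones, and no hydrogen-atom donor is present to isomerise or reduce.

**Step 10 (ten-membered ring closure).**
- What may go wrong: intermolecular coupling to dimers and oligomers, and loss of iodine by protonation of the organometallic intermediate. Closing a ten-membered ring that contains an (E)-alkene and an sp2 carbon is slow compared with these processes.
- Fallback (sets out from 14, returns at 16, so step 11 is skipped): an anionic acylation in place of the chromium-mediated addition.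
 - Pinnick oxidation (NaClO2, NaH2PO4, 2-methylbut-2-ene) gives the carboxylic acid F5.
 - Coupling with MeNH(OMe)·HCl (EDC, i-Pr2NEt) gives the Weinreb amide F6.
 - Iodine–lithium exchange with t-BuLi (2 equiv, THF, −100 °C, high dilution) and immediate intramolecular attack on the amide (Parham-type cyclisation) give the enone 16 directly. The chelated adduct prevents a second addition.

**Step 19 (final dehydration).**
- What may go wrong: loss of H-7 instead of a methyl hydrogen, because H-7 is activated by the ketone; this leads into conjugation and deletes C7. Substitution to the tertiary chloride may also compete.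
- Fallback (sets out from 23, returns at 33): the isopropenyl group is made by kinetic protonation and not by elimination, before any ester is present.
 - Deliberate elimination into conjugation (MsCl, Et3N, then DBU) gives the isopropylidene enone F7.
 - Kinetic α′-deprotonation (KN(SiMe3)2, −78 °C) and oxidation with the same oxaziridine give the 9α-hydroxy enone F8, and TESOTf/2,6-lutidine gives its triethylsilyl ether F9.
 - Equilibration to the extended dienolate (KOt-Bu, t-BuOH/THF) and fast quenching into cold aqueous acetic acid, which protonates C7 kinetically, give the deconjugated isopropenyl ketone F10.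
 - AcOH/THF/H2O removes the triethylsilyl group to give the 9-alcohol F11, and 27 with pyridine/DMAP gives the tiglate F12.
 - HF·pyridine gives the C3 alcohol F13, and 30 with pyridine/DMAP gives 33.

**Step 15 (C9 hydroxylation).**
- What may go wrong: enolisation toward C7, followed by β-elimination of the silyloxy group, or incomplete facial selectivity of oxygen transfer, since both α-hydrogens are hindered by the angular methyl.
- Fallback (sets out from 23, returns at 33): the detour written out under step 19 through F7–F13. There C9 is the only kinetically accessible α′-position of a cross-conjugated enone, so no regiochemical choice arises.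

## Further compounds

F1 | step 12 | (2E,6R,7S)-6-[(tert-butyldimethylsilyl)oxy]-7,8-dimethylcyclodec-2-ene-1,8-diol (epimers at C1 and C8) | OC1/C=C/CC[C@@H](O[Si](C)(C)C(C)(C)C)[C@H](C)C(C)(O)CC1
F2 | step 12 | (2E,6R,7S)-6-[(tert-butyldimethylsilyl)oxy]-8-hydroxy-7,8-dimethylcyclodec-2-en-1-one (C8 epimers) | O=C1/C=C/CC[C@@H](O[Si](C)(C)C(C)(C)C)[C@H](C)C(C)(O)CC1
F3 | step 12 | methyl oxalate of the tertiary alcohol F2 | O=C1/C=C/CC[C@@H](O[Si](C)(C)C(C)(C)C)[C@H](C)C(C)(OC(=O)C(=O)OC)CC1
F4 | step 12 | caesium oxalate derived from F3 | O=C1/C=C/CC[C@@H](O[Si](C)(C)C(C)(C)C)[C@H](C)C(C)(OC(=O)C(=O)[O-])CC1.[Cs+]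
F5 | step 10 | (5R,6R,9E)-6-[(tert-butyldimethylsilyl)oxy]-10-iodo-5-methyl-4-methylidenedec-9-enoic acid | I/C=C/CC[C@@H](O[Si](C)(C)C(C)(C)C)[C@H](C)C(=C)CCC(=O)O
F6 | step 10 | (5R,6R,9E)-6-[(tert-butyldimethylsilyl)oxy]-10-iodo-N-methoxy-N,5-dimethyl-4-methylidenedec-9-enamide | I/C=C/CC[C@@H](O[Si](C)(C)C(C)(C)C)[C@H](C)C(=C)CCC(=O)N(C)OC
F7 | step 19 | (4aS,5R,6R,8aS)-6-[(tert-butyldimethylsilyl)oxy]-4a,5-dimethyl-3-(propan-2-ylidene)octahydronaphthalen-2(1H)-one | CC(C)=C1C[C@]2(C)[C@@H](C)[C@H](O[Si](C)(C)C(C)(C)C)CC[C@H]2CC1=O
F8 | step 19 | (1S,4aR,5R,6R,8aR)-6-[(tert-butyldimethylsilyl)oxy]-1-hydroxy-4a,5-dimethyl-3-(propan-2-ylidene)octahydronaphthalen-2(1H)-one | CC(C)=C1C[C@]2(C)[C@@H](C)[C@H](O[Si](C)(C)C(C)(C)C)CC[C@H]2[C@H](O)C1=O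
F9 | step 19 | triethylsilyl ether of F8 at the C9 oxygen | CC(C)=C1C[C@]2(C)[C@@H](C)[C@H](O[Si](C)(C)C(C)(C)C)CC[C@H]2[C@H](O[Si](CC)(CC)CC)C1=O
F10 | step 19 | (1S,3S,4aR,5R,6R,8aR)-6-[(tert-butyldimethylsilyl)oxy]-4a,5-dimethyl-3-(prop-1-en-2-yl)-1-[(triethylsilyl)oxy]octahydronaphthalen-2(1H)-one | C=C(C)[C@@H]1C[C@]2(C)[C@@H](C)[C@H](O[Si](C)(C)C(C)(C)C)CC[C@H]2[C@H](O[Si](CC)(CC)CC)C1=O
F11 | step 19 | (1S,3S,4aR,5R,6R,8aR)-6-[(tert-butyldimethylsilyl)oxy]-1-hydroxy-4a,5-dimethyl-3-(prop-1-en-2-yl)octahydronaphthalen-2(1H)-one | C=C(C)[C@@H]1C[C@]2(C)[C@@H](C)[C@H](O[Si](C)(C)C(C)(C)C)CC[C@H]2[C@H](O)C1=O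
F12 | step 19 | (1S,3S,4aR,5R,6R,8aR)-6-[(tert-butyldimethylsilyl)oxy]-4a,5-dimethyl-2-oxo-3-(prop-1-en-2-yl)decahydronaphthalen-1-yl (E)-2-methylbut-2-enoate | C=C(C)[C@@H]1C[C@]2(C)[C@@H](C)[C@H](O[Si](C)(C)C(C)(C)C)CC[C@H]2[C@H](OC(=O)/C(C)=C/C)C1=O
F13 | step 19 | (1S,3S,4aR,5R,6R,8aR)-6-hydroxy-4a,5-dimethyl-2-oxo-3-(prop-1-en-2-yl)decahydronaphthalen-1-yl (E)-2-methylbut-2-enoate | C=C(C)[C@@H]1C[C@]2(C)[C@@H](C)[C@H](O)CC[C@H]2[C@H](OC(=O)/C(C)=C/C)C1=O
F0 | step 15 | none | none
A1 | alternative 1 | 1-[(E)-2-(2-trimethylsilylethoxy)ethenyl]-2,3-dimethyl-4-[(triisopropylsilyl)oxy]cyclohex-1-ene (ring-A diene; C3 and C4 as in the target) | C[C@@H]1C(C)=C(/C=C/OCC[Si](C)(C)C)CC[C@H]1O[Si](C(C)C)(C(C)C)C(C)C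
A2 | alternative 1 | but-3-en-2-one (methyl vinyl ketone) | CC(=O)C=C
A3 | alternative 1 | 7-acetyl-4,5-dimethyl-8-[2-(trimethylsilyl)ethoxy]-3-[(triisopropylsilyl)oxy]octal-9-ene (eremophilane numbering) | CC(=O)[C@@H]1C[C@]2(C)[C@@H](C)[C@H](O[Si](C(C)C)(C(C)C)C(C)C)CCC2=C[C@@H]1OCC[Si](C)(C)C
A4 | alternative 2 | (2E,6E)-farnesyl diphosphate | CC(C)=CCC/C(C)=C/CC/C(C)=C/COP(=O)(O)OP(=O)(O)O
A5 | alternative 2 | (+)-aristolochene | C=C(C)[C@@H]1C[C@]2(C)[C@@H](C)CCCC2=CC1
A6 | alternative 3 | 2-methoxy-5-methyl-1,4-benzoquinone | CC1=CC(=O)C(OC)=CC1=O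
A7 | alternative 3 | (Z)-tert-butyldimethyl(penta-1,3-dien-3-yloxy)silane | C=C/C(O[Si](C)(C)C(C)(C)C)=C/C
A8 | alternative 3 | cis-fused 8-methoxy-4,5-dimethyl-3-[(tert-butyldimethylsilyl)oxy] bicyclic 2,7-diene-6,9-dione (eremophilane numbering) | O=C1C=C(OC)C(=O)[C@H]2CC=C(O[Si](C)(C)C(C)(C)C)[C@@H](C)[C@@]12C
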